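## Retrosynthetic overview

1. The ten-membered ring is closed last, at C9–C10, by a nickel-catalysed, chromium-mediated alkenyl iodide–aldehyde coupling that also creates the C9 carbinol.
2. Before that, the C6–C7 bond and the γ-lactone are made in one operation by an iridium-catalysed transfer-hydrogenative coupling of an epoxy alcohol (fragment A) with a Morita–Baylis–Hillman ester (fragment B) that already carries the C8 3-methylbut-2-enoate.
3. Fragment A (C1–C6, C10, C14, C15): cis-epoxide by Sharpless epoxidation of a (Z,Z)-dienol, Z-iodoalkene by Stork–Zhao olefination, Z-trisubstituted alkene by ring cleavage of 3-methylcyclohex-2-enone.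
4. Fragment B (C7–C9, C11–C13): C8 from (S)-but-3-ene-1,2-diol via glyceraldehyde acetonide, Morita–Baylis–Hillman reaction with methyl acrylate, then two 3-methylbut-2-enoates (one is the leaving group, one stays).
5. Ring order: oxirane (in fragment A), then α-methylene-γ-butyrolactone (fragment union), then the cyclodecene (last step).

Assumption: positions are given in germacrane numbering (C4–C5 epoxide, C6 lactone carbinol, C8 ester carbon, C9 free carbinol, C1=C10 ring alkene), and the ligand antipodes written in steps 13 and 16 stand for those that give Re-face addition at the C6 aldehyde and Si-face addition at the C9 aldehyde, to be confirmed in a first run.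

## Route

Step 1
Reactants: 1 3-methylcyclohex-2-en-1-one
Product: 3 racemic 6-hydroxy-3-methylcyclohex-2-en-1-one, via sodium dienolate 2 (not isolated)
Conditions: NaN(SiMe3)2, THF, −78 °C; then 2-(phenylsulfonyl)-3-phenyloxaziridine, −78 °C; AcOH quench
Reagents that add atoms: 2-(phenylsulfonyl)-3-phenyloxaziridine, O=S(=O)(c1ccccc1)N1OC1c1ccccc1
Why: Kinetic deprotonation at C6 gives the cross-conjugated dienolate, which is hydroxylated by the N-sulfonyloxaziridine (Davis oxidation); the new stereocentre is destroyed in step 2.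

Step 2
Reactants: 3 racemic 6-hydroxy-3-methylcyclohex-2-en-1-one
Product: 4 methyl (2Z)-3-methyl-6-oxohex-2-enoate
Conditions: Pb(OAc)4, MeOH/toluene (1:1), 0 °C
Reagents that add atoms: methanol, CO
Why: Pb(OAc)4 cleaves the α-hydroxy ketone through its methanol hemiketal (Criegee-type glycol cleavage) to ester and aldehyde, and the Z geometry of the trisubstituted alkene is inherited from the six-membered ring.

Step 3
Reactants: 5 iodoethane
Product: 6 ethyltriphenylphosphonium iodide
Conditions: PPh3, toluene, 110 °C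
Reagents that add atoms: triphenylphosphine, c1ccc(cc1)P(c1ccccc1)c1ccccc1
Why: SN2 quaternisation of the phosphine by a primary iodide gives the salt as a filterable solid.

Step 4
Reactants: 6 ethyltriphenylphosphonium iodide; 4 methyl (2Z)-3-methyl-6-oxohex-2-enoate
Product: 10 methyl (2Z,6Z)-7-iodo-3-methylocta-2,6-dienoate, via ethylidenetriphenylphosphorane 7 (not isolated), via (1-iodoethyl)triphenylphosphonium iodide 8 (not isolated), via (1-iodoethylidene)triphenylphosphorane 9 (not isolated)
Conditions: n-BuLi, THF, 0 °C; I2, −78 °C; NaN(SiMe3)2, −20 °C; then 4, −78 °C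
Reagents that add atoms: iodine, I-I
Why: Stork–Zhao olefination, in which the α-iodo ylide adds to the aldehyde under kinetic control to give the (Z)-2-iodoalk-2-ene (iodine cis to the chain) while the enoate is inert at −78 °C.

Step 5
Reactants: 10 methyl (2Z,6Z)-7-iodo-3-methylocta-2,6-dienoate
Product: 11 (2Z,6Z)-7-iodo-3-methylocta-2,6-dien-1-ol
Conditions: i-Bu2AlH (2.2 equiv), CH2Cl2, −78 °C; aq. potassium sodium tartrate
Reagents that add atoms: none
Why: 1,2-Reduction of the conjugated ester by the aluminium hydride gives the allylic alcohol without touching the alkenyl iodide or either alkene geometry.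

Step 6
Reactants: 11 (2Z,6Z)-7-iodo-3-methylocta-2,6-dien-1-ol
Product: 12 [(2S,3R)-3-[(3Z)-4-iodopent-3-en-1-yl]-3-methyloxiran-2-yl]methanol
Conditions: Ti(Oi-Pr)4 (0.2 equiv), L-(+)-diethyl tartrate (0.24 equiv), t-BuOOH, 4 Å sieves, CH2Cl2, −20 °C
Reagents that add atoms: tert-butyl hydroperoxide, CC(C)(C)OO
Why: Sharpless asymmetric epoxidation, in which the L-(+)-tartrate titanium catalyst delivers oxygen to one face of the (Z)-allylic alcohol (nerol-type) to give the (2S,3R) cis-epoxide that becomes C5 (S) and C4 (R), while the iodoalkene is not an allylic alcohol and does not react.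

Step 7
Reactants: 13 (2S)-but-3-ene-1,2-diol
Product: 14 (4S)-4-ethenyl-2,2-dimethyl-1,3-dioxolane
Conditions: 2,2-dimethoxypropane, PPTS (cat.), CH2Cl2, 23 °C
Reagents that add atoms: 2,2-dimethoxypropane, COC(C)(C)OC
Why: Acid-catalysed transketalisation ties the 1,2-diol up as its acetonide.

Step 8
Reactants: 14 (4S)-4-ethenyl-2,2-dimethyl-1,3-dioxolane
Product: 16 (4R)-2,2-dimethyl-1,3-dioxolane-4-carbaldehyde, via ozonide 15 (not isolated)
Conditions: O3, CH2Cl2, −78 °C; then Me2S, −78 to 23 °C
Reagents that add atoms: ozone, [O-][O+]=O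
Why: Ozonolysis with reductive work-up cleaves the vinyl group to the aldehyde, made fresh because it polymerises on storage, and the stereocentre is untouched (S becomes R only by a change of priorities).

Step 9
Reactants: 16 (4R)-2,2-dimethyl-1,3-dioxolane-4-carbaldehyde; 17 methyl prop-2-enoate
Product: 18 methyl (3RS)-3-[(4R)-2,2-dimethyl-1,3-dioxolan-4-yl]-3-hydroxy-2-methylidenepropanoate (about 7:3 mixture of C3 epimers)
Conditions: DABCO (0.5 equiv), 17 (3 equiv), 1,4-dioxane/H2O, 23 °C, 3 d
Reagents that add atoms: none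
Why: Morita–Baylis–Hillman reaction of the DABCO-derived ammonium enolate with an aldehyde that does not racemise under these conditions; the new carbinol centre is of no consequence because it is lost at the π-allyl stage in step 13.

Step 10
Reactants: 18 methyl (3RS)-3-[(4R)-2,2-dimethyl-1,3-dioxolan-4-yl]-3-hydroxy-2-methylidenepropanoate
Product: 19 methyl (3RS,4R)-3,4,5-trihydroxy-2-methylidenepentanoate
Conditions: AcOH/H2O (4:1), 23 °C; toluene azeotrope
Reagents that add atoms: none
Why: Mild aqueous acid hydrolyses the terminal acetonide, and a weak acid at room temperature is chosen so that the γ-hydroxy ester does not lactonise.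

Step 11
Reactants: 19 methyl (3RS,4R)-3,4,5-trihydroxy-2-methylidenepentanoate
Product: 20 methyl (3RS,4R)-5-[(tert-butyldimethylsilyl)oxy]-3,4-dihydroxy-2-methylidenepentanoate
Conditions: TBSCl (1.05 equiv), imidazole, CH2Cl2/DMF, 0 °C
Reagents that add atoms: tert-butyldimethylsilyl chloride, CC(C)(C)[Si](C)(C)Cl
Why: The primary hydroxyl is silylated selectively for steric reasons.

Step 12
Reactants: 20 methyl (3RS,4R)-5-[(tert-butyldimethylsilyl)oxy]-3,4-dihydroxy-2-methylidenepentanoate; 21 3-methylbut-2-enoyl chloride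
Product: 22 methyl (3RS,4R)-5-[(tert-butyldimethylsilyl)oxy]-3,4-bis[(3-methylbut-2-enoyl)oxy]-2-methylidenepentanoate
Conditions: 21 (3 equiv), pyridine, DMAP (0.1 equiv), CH2Cl2, 0 to 23 °C
Reagents that add atoms: none
Why: DMAP-catalysed acylation of both secondary hydroxyls, with pyridine as base to avoid deconjugation through the vinylketene; the C3 ester is the later leaving group, the C4 ester is the ester of the target, and any SN2' isomer of the C3 ester would give the same π-allyl.

Step 13
Reactants: 12 [(2S,3R)-3-[(3Z)-4-iodopent-3-en-1-yl]-3-methyloxiran-2-yl]methanol; 22 methyl (3RS,4R)-5-[(tert-butyldimethylsilyl)oxy]-3,4-bis[(3-methylbut-2-enoyl)oxy]-2-methylidenepentanoate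
Product: 25 (1S)-2-[(tert-butyldimethylsilyl)oxy]-1-{(2R,3S)-2-[(2S,3R)-3-[(3Z)-4-iodopent-3-en-1-yl]-3-methyloxiran-2-yl]-4-methylidene-5-oxooxolan-3-yl}ethyl 3-methylbut-2-enoate, via epoxy aldehyde 23 (not isolated), via hydroxy ester 24 (not isolated)
Conditions: [Ir(cod)Cl]2 (5 mol%), (R)-SEGPHOS (10 mol%), 4-cyano-3-nitrobenzoic acid (20 mol%), K3PO4 (1 equiv), 22 (1.5 equiv), THF, 60 °C; then PPTS (cat.), CH2Cl2, 23 °C
Reagents that add atoms: none
Why: Proposed new method: an iridium-catalysed transfer-hydrogenative coupling of a primary epoxy alcohol with a γ-substituted Morita–Baylis–Hillman ester, not yet shown for such donors or alcohols, in which the cyclometallated trivalent iridium C,O-benzoate dehydrogenates 12 to aldehyde 23, the iridium hydride is deprotonated to a monovalent iridate that ionises the activated allylic ester of 22 (both C3 epimers converge), and the primary σ-allyl iridium with the C8 side chain pseudo-equatorial adds at C7 through a closed chair transition state to the ligand-selected Re face of the aldehyde (6R, catalyst control against the Felkin bias of the epoxide) and anti to the C8–O bond (7R, matched with the resident centre), giving anti adduct 24 whose hydroxyl closes the trans-lactone; the closest known reaction types are the iridium-catalysed anti-crotylation and 2-(alkoxycarbonyl)allylation of primary alcohols with allylic acetates or carbonates.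

Step 14
Reactants: 25 (the silyl ether from step 13)
Product: 26 (1S)-2-hydroxy-1-{(2R,3S)-2-[(2S,3R)-3-[(3Z)-4-iodopent-3-en-1-yl]-3-methyloxiran-2-yl]-4-methylidene-5-oxooxolan-3-yl}ethyl 3-methylbut-2-enoate
Conditions: HF·pyridine, pyridine, THF, 0 °C
Reagents that add atoms: none
Why: Fluoride cleaves the primary silyl ether, and the buffered acidic medium suppresses 1,2-acyl migration of the C8 ester and leaves epoxide and lactone intact.

Step 15
Reactants: 26 (the primary alcohol from step 14)
Product: 27 (1S)-1-{(2R,3R)-2-[(2S,3R)-3-[(3Z)-4-iodopent-3-en-1-yl]-3-methyloxiran-2-yl]-4-methylidene-5-oxooxolan-3-yl}-2-oxoethyl 3-methylbut-2-enoate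
Conditions: Dess–Martin periodinane, pyridine, CH2Cl2, 0 °C
Reagents that add atoms: none
Why: Dess–Martin oxidation under buffered, non-basic conditions gives the α-acyloxy aldehyde without epimerising C8 (the ring carbon becomes R only by a change of priorities), and it is used at once.

Step 16
Reactants: 27 (the iodo aldehyde from step 15)
Product: 28 CNP0188779.1, (1(10)Z,4R,5S,6R,7S,8S,9S)-4,5-epoxy-9-hydroxy-8-[(3-methylbut-2-enoyl)oxy]germacra-1(10),11(13)-dien-12,6-olide
Conditions: CrCl2 (6 equiv), (S)-N-[2-(4-isopropyl-4,5-dihydro-1,3-oxazol-2-yl)-6-methylphenyl]methanesulfonamide (6.6 equiv), Et3N (6.6 equiv), THF, 23 °C; then NiCl2 (0.3 equiv), 27 added over 12 h (final 2 mM), 23 °C; ethylenediamine work-up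
Reagents that add atoms: none
Why: Nozaki–Hiyama–Kishi reaction in which zerovalent nickel inserts into the C–I bond with retention of the Z geometry, the alkenyl group passes to chromium and adds to the aldehyde to close the ten-membered ring, the chiral sulfonamide on chromium directing attack to the Si face (9S, reagent control) and high dilution suppressing dimers.

## Compound list

1 | 3-methylcyclohex-2-en-1-one | CC1=CC(=O)CCC1 | starting material
2 | sodium 5-methylcyclohexa-1,5-dien-1-olate (cross-conjugated dienolate of 1) | CC1=CC([O-])=CCC1.[Na+] | intermediate (not isolated)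
3 | racemic 6-hydroxy-3-methylcyclohex-2-en-1-one | CC1=CC(=O)C(O)CC1 | intermediate
4 | methyl (2Z)-3-methyl-6-oxohex-2-enoate | COC(=O)/C=C(/C)CCC=O | intermediate
5 | iodoethane | CCI | starting material
6 | ethyltriphenylphosphonium iodide | CC[P+](c1ccccc1)(c1ccccc1)c1ccccc1.[I-] | intermediate
7 | ethylidenetriphenylphosphorane | CC=P(c1ccccc1)(c1ccccc1)c1ccccc1 | intermediate (not isolated)
8 | (1-iodoethyl)triphenylphosphonium iodide (racemic) | CC(I)[P+](c1ccccc1)(c1ccccc1)c1ccccc1.[I-] | intermediate (not isolated)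
9 | (1-iodoethylidene)triphenylphosphorane | CC(I)=P(c1ccccc1)(c1ccccc1)c1ccccc1 | intermediate (not isolated)
10 | methyl (2Z,6Z)-7-iodo-3-methylocta-2,6-dienoate | COC(=O)/C=C(/C)CC/C=C(/C)I | intermediate
11 | (2Z,6Z)-7-iodo-3-methylocta-2,6-dien-1-ol | OC/C=C(/C)CC/C=C(/C)I | intermediate
12 | [(2S,3R)-3-[(3Z)-4-iodopent-3-en-1-yl]-3-methyloxiran-2-yl]methanol (fragment A) | OC[C@@H]1O[C@]1(C)CC/C=C(/C)I | intermediate
13 | (2S)-but-3-ene-1,2-diol | C=C[C@H](O)CO | starting material
14 | (4S)-4-ethenyl-2,2-dimethyl-1,3-dioxolane | C=C[C@H]1COC(C)(C)O1 | intermediate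
15 | 3-[(4R)-2,2-dimethyl-1,3-dioxolan-4-yl]-1,2,4-trioxolane (ozonide, epimers at the trioxolane carbon) | O1OC(OC1)[C@H]1COC(C)(C)O1 | intermediate (not isolated)
16 | (4R)-2,2-dimethyl-1,3-dioxolane-4-carbaldehyde | O=C[C@H]1COC(C)(C)O1 | intermediate
17 | methyl prop-2-enoate (methyl acrylate) | C=CC(=O)OC | starting material
18 | methyl (3RS)-3-[(4R)-2,2-dimethyl-1,3-dioxolan-4-yl]-3-hydroxy-2-methylidenepropanoate | C=C(C(=O)OC)C(O)[C@H]1COC(C)(C)O1 | intermediate
19 | methyl (3RS,4R)-3,4,5-trihydroxy-2-methylidenepentanoate | C=C(C(=O)OC)C(O)[C@H](O)CO | intermediate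
20 | methyl (3RS,4R)-5-[(tert-butyldimethylsilyl)oxy]-3,4-dihydroxy-2-methylidenepentanoate | C=C(C(=O)OC)C(O)[C@H](O)CO[Si](C)(C)C(C)(C)C | intermediate
21 | 3-methylbut-2-enoyl chloride | CC(C)=CC(=O)Cl | starting material
22 | methyl (3RS,4R)-5-[(tert-butyldimethylsilyl)oxy]-3,4-bis[(3-methylbut-2-enoyl)oxy]-2-methylidenepentanoate (fragment B) | C=C(C(=O)OC)C(OC(=O)C=C(C)C)[C@H](OC(=O)C=C(C)C)CO[Si](C)(C)C(C)(C)C | intermediate
23 | (2R,3R)-3-[(3Z)-4-iodopent-3-en-1-yl]-3-methyloxirane-2-carbaldehyde | O=C[C@@H]1O[C@]1(C)CC/C=C(/C)I | intermediate (not isolated)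
24 | methyl (3R,4S)-5-[(tert-butyldimethylsilyl)oxy]-3-{(R)-hydroxy[(2S,3R)-3-[(3Z)-4-iodopent-3-en-1-yl]-3-methyloxiran-2-yl]methyl}-4-[(3-methylbut-2-enoyl)oxy]-2-methylidenepentanoate | C=C(C(=O)OC)[C@H]([C@@H](O)[C@@H]1O[C@]1(C)CC/C=C(/C)I)[C@H](OC(=O)C=C(C)C)CO[Si](C)(C)C(C)(C)C | intermediate (not isolated)
25 | (1S)-2-[(tert-butyldimethylsilyl)oxy]-1-{(2R,3S)-2-[(2S,3R)-3-[(3Z)-4-iodopent-3-en-1-yl]-3-methyloxiran-2-yl]-4-methylidene-5-oxooxolan-3-yl}ethyl 3-methylbut-2-enoate | C=C1C(=O)O[C@H]([C@@H]1[C@H](OC(=O)C=C(C)C)CO[Si](C)(C)C(C)(C)C)[C@@H]1O[C@]1(C)CC/C=C(/C)I | intermediate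
26 | (1S)-2-hydroxy-1-{(2R,3S)-2-[(2S,3R)-3-[(3Z)-4-iodopent-3-en-1-yl]-3-methyloxiran-2-yl]-4-methylidene-5-oxooxolan-3-yl}ethyl 3-methylbut-2-enoate | C=C1C(=O)O[C@H]([C@@H]1[C@H](OC(=O)C=C(C)C)CO)[C@@H]1O[C@]1(C)CC/C=C(/C)I | intermediate
27 | (1S)-1-{(2R,3R)-2-[(2S,3R)-3-[(3Z)-4-iodopent-3-en-1-yl]-3-methyloxiran-2-yl]-4-methylidene-5-oxooxolan-3-yl}-2-oxoethyl 3-methylbut-2-enoate | C=C1C(=O)O[C@H]([C@@H]1[C@H](OC(=O)C=C(C)C)C=O)[C@@H]1O[C@]1(C)CC/C=C(/C)I | intermediate
28 | CNP0188779.1, (1(10)Z,4R,5S,6R,7S,8S,9S)-4,5-epoxy-9-hydroxy-8-[(3-methylbut-2-enoyl)oxy]germacra-1(10),11(13)-dien-12,6-olide (trans-fused lactone, cis-epoxide) | C=C1C(=O)O[C@@H]2[C@@H]1[C@H](OC(=O)C=C(C)C)[C@@H](O)/C(C)=C\CC[C@@]1(C)O[C@@H]21 | target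

## Step count and risks

Total step count: 16. Longest linear sequence: 10 steps (13 to 28, steps 7–16); the other arm is 9 steps (1 to 28, steps 1, 2, 4, 5, 6, 13–16) and the phosphonium salt is a one-step side branch.

The three steps most likely to fail:

**Step 13 (new iridium coupling).** The risks are:
- insertion of the monovalent iridium intermediate into the alkenyl C–I bond;
- erosion of the anti selectivity, because the 2-ester destabilises the syn π-allyl;
- incomplete catalyst control against the Felkin preference of the epoxy aldehyde;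
- oxa-Michael addition to the acrylate, or loss of the C8 ester by β-elimination.

The fallback uses known chemistry, sets out from 12 and 22 and comes back at 25. Alcohol 12 is oxidised with Dess–Martin periodinane to epoxy aldehyde 23, now isolated. Ester 22 is treated with MgBr2·OEt2 in THF (SN2' displacement of the allylic ester) to give methyl (2Z,4S)-2-(bromomethyl)-5-[(tert-butyldimethylsilyl)oxy]-4-[(3-methylbut-2-enoyl)oxy]pent-2-enoate F1. Indium powder in THF/H2O joins 23 and F1 in a Barbier allylation. The Z bromide gives the syn adduct, the epoxy aldehyde reacts in the Felkin sense, and the allyl face anti to the C8–O bond is used, so all three substrate preferences point the same way and give the 6-epi hydroxy ester F2, which is kept open-chain. A Mitsunobu reaction (PPh3, DIAD, ClCH2CO2H) inverts C6 and gives the C6 chloroacetate F3. Thiourea/NaHCO3 removes the chloroacetyl group to give 24, which lactonises (PPTS) to 25. Inverting C6 alone turns the syn/Felkin adduct into the required 6R trans-lactone.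

**Step 16 (ring closure).** The risks are a slow medium-ring closure, the wrong sense or low level of induction at C9, and Lewis-acid damage to the epoxide. The fallback sets out from 27 and comes back at 28. The ring is closed without chiral ligand (CrCl2, NiCl2 cat., DMSO, 2 mM), accepting a C9 mixture that contains 9-epi-28 F4. The mixture is oxidised with Dess–Martin periodinane to the single C9 enone F5. Reagent-controlled 1,2-reduction (the 2-methyl-CBS-oxazaborolidine antipode that gives 9S, catecholborane, toluene, −78 °C) then gives 28.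

**Step 10 (acetonide hydrolysis).** The risk is γ-lactonisation of the C4 hydroxyl onto the methyl ester under acid. The fallback sets out from 13 and comes back at 20, and needs no acid once the ester is present. Diol 13 is silylated (TBSCl, imidazole) to (2S)-1-[(tert-butyldimethylsilyl)oxy]but-3-en-2-ol F6. 4-Methoxybenzyl trichloroacetimidate with catalytic camphorsulfonic acid gives tert-butyl{[(2S)-2-[(4-methoxybenzyl)oxy]but-3-en-1-yl]oxy}dimethylsilane F7. Ozonolysis (O3, then Me2S) gives (2R)-3-[(tert-butyldimethylsilyl)oxy]-2-[(4-methoxybenzyl)oxy]propanal F8. Morita–Baylis–Hillman reaction with 17 and DABCO gives methyl (3RS,4R)-5-[(tert-butyldimethylsilyl)oxy]-3-hydroxy-4-[(4-methoxybenzyl)oxy]-2-methylidenepentanoate F9. DDQ in CH2Cl2/pH 7 buffer removes the 4-methoxybenzyl group under neutral conditions to give 20.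

## Further compounds

F1 | step 13 | methyl (2Z,4S)-2-(bromomethyl)-5-[(tert-butyldimethylsilyl)oxy]-4-[(3-methylbut-2-enoyl)oxy]pent-2-enoate | COC(=O)/C(CBr)=C/[C@H](OC(=O)C=C(C)C)CO[Si](C)(C)C(C)(C)C
F2 | step 13 | 6-epi hydroxy ester (C6 epimer of 24, (S)-carbinol, otherwise as 24) | C=C(C(=O)OC)[C@H]([C@H](O)[C@@H]1O[C@]1(C)CC/C=C(/C)I)[C@H](OC(=O)C=C(C)C)CO[Si](C)(C)C(C)(C)C
F3 | step 13 | C6 chloroacetate (chloroacetic ester of 24 at the C6 hydroxyl, C6 R) | C=C(C(=O)OC)[C@H]([C@@H](OC(=O)CCl)[C@@H]1O[C@]1(C)CC/C=C(/C)I)[C@H](OC(=O)C=C(C)C)CO[Si](C)(C)C(C)(C)C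
F4 | step 16 | 9-epi-28 (9R epimer of the target) | C=C1C(=O)O[C@@H]2[C@@H]1[C@H](OC(=O)C=C(C)C)[C@H](O)/C(C)=C\CC[C@@]1(C)O[C@@H]21
F5 | step 16 | C9 enone (9-oxo analogue of 28) | C=C1C(=O)O[C@@H]2[C@@H]1[C@H](OC(=O)C=C(C)C)C(=O)/C(C)=C\CC[C@@]1(C)O[C@@H]21
F6 | step 10 | (2S)-1-[(tert-butyldimethylsilyl)oxy]but-3-en-2-ol | C=C[C@H](O)CO[Si](C)(C)C(C)(C)C
F7 | step 10 | tert-butyl{[(2S)-2-[(4-methoxybenzyl)oxy]but-3-en-1-yl]oxy}dimethylsilane | C=C[C@H](OCc1ccc(OC)cc1)CO[Si](C)(C)C(C)(C)C
F8 | step 10 | (2R)-3-[(tert-butyldimethylsilyl)oxy]-2-[(4-methoxybenzyl)oxy]propanal | O=C[C@H](OCc1ccc(OC)cc1)CO[Si](C)(C)C(C)(C)C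
F9 | step 10 | methyl (3RS,4R)-5-[(tert-butyldimethylsilyl)oxy]-3-hydroxy-4-[(4-methoxybenzyl)oxy]-2-methylidenepentanoate | C=C(C(=O)OC)C(O)[C@H](OCc1ccc(OC)cc1)CO[Si](C)(C)C(C)(C)C
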